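**Retrosynthetic overview**
- The seven-membered lactone C–O bond is cut last, giving a diaryl ether hydroxy acid; lactonisation closes the final ring.
- The diaryl ether C–O bond is cut by an Ullmann disconnection into two fragments of similar size: a bromo-chromene carboxylic acid (fragment A) and a prenylated tetra-oxygenated phenol (fragment B).
- Fragment A: the pyran ring comes from 3-methylbut-2-enal and 2-bromo-4,6-dihydroxybenzaldehyde, which is made from resorcinol by meta C–H borylation/bromination and Vilsmeier formylation.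
- Fragment B: hydroquinone is elaborated by directed ortho-metalation/hydroxylation, O-methylation, para-bromination/hydroxylation and a second directed metalation/prenylation.
- Ring order: both benzene rings are bought, the pyran ring is formed within fragment A (step 5), and the dioxepinone ring is formed last (step 18).

Assumption: the target SMILES contains no stereocentre or other stereogenic element, so the compound is achiral and no stereocontrol is needed.

**Fragment A**

Step 1
Reactants: 1 resorcinol (benzene-1,3-diol)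
Product: 2 1,3-dimethoxybenzene
Conditions: MeI (2.5 equiv), K2CO3 (3 equiv), acetone, reflux
Reagents that add atoms: iodomethane, CI
Why: Williamson ether synthesis gives the bis-methyl ether, which protects both phenols and makes the arene a clean 1,3-disubstituted substrate for the next two steps.

Step 2
Reactants: 2 1,3-dimethoxybenzene
Product: 4 1-bromo-3,5-dimethoxybenzene, via arylboronic pinacol ester 3 (not isolated)
Conditions: [Ir(OMe)(cod)]2 (1 mol%), 4,4'-di-tert-butyl-2,2'-bipyridine (2 mol%), B2pin2 (1.0 equiv), THF, 80 °C; then CuBr2 (3 equiv), MeOH/H2O 1:1, 80 °C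
Reagents that add atoms: bis(pinacolato)diboron, CC1(C)OB(OC1(C)C)B1OC(C)(C)C(C)(C)O1 (boryl group of intermediate 3 only); copper dibromide, [Cu+2].[Br-].[Br-] (bromine of 4)
Why: Sterically controlled iridium-catalysed C–H borylation attacks the only C–H without an ortho substituent (C5), and copper-mediated bromodeboronation (Hartwig meta-halogenation sequence) swaps boron for bromine.

Step 3
Reactants: 4 1-bromo-3,5-dimethoxybenzene
Product: 5 2-bromo-4,6-dimethoxybenzaldehyde
Conditions: POCl3 (2 equiv), DMF, 0 to 100 °C; aqueous NaOAc work-up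
Reagents that add atoms: N,N-dimethylformamide, CN(C)C=O (formyl carbon); water, O (carbonyl oxygen on hydrolysis)
Why: Vilsmeier–Haack formylation goes para to one methoxy group and ortho to the other, next to bromine and not between the two methoxy groups, which sets the 2-bromo-4,6-dioxygenated pattern of ring A.

Step 4
Reactants: 5 2-bromo-4,6-dimethoxybenzaldehyde
Product: 6 2-bromo-4,6-dihydroxybenzaldehyde
Conditions: BBr3 (4 equiv), CH2Cl2, −78 °C to rt; aqueous work-up
Reagents that add atoms: none
Why: Lewis-acid ether cleavage with BBr3 removes both methyl groups and leaves the aryl bromide and the aldehyde untouched.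

Step 5
Reactants: 6 2-bromo-4,6-dihydroxybenzaldehyde; 7 3-methylbut-2-enal
Product: 8 7-bromo-5-hydroxy-2,2-dimethyl-2H-chromene-6-carbaldehyde
Conditions: 3-methylbut-2-enal (1.5 equiv), ethylenediammonium diacetate (20 mol%), xylene, 140 °C
Reagents that add atoms: none
Why: Knoevenagel-type condensation at the carbon between the two hydroxyl groups followed by 6π-oxa-electrocyclisation (formal [3+3] chromene annulation) closes the pyran onto the non-chelated 4-OH, while the aldehyde-chelated OH stays free and the position next to bromine is hindered.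

Step 6
Reactants: 8 7-bromo-5-hydroxy-2,2-dimethyl-2H-chromene-6-carbaldehyde
Product: 9 7-bromo-5-(methoxymethoxy)-2,2-dimethyl-2H-chromene-6-carbaldehyde
Conditions: NaH (1.3 equiv), DMF, 0 °C; MOMCl (1.5 equiv), 0 °C to rt
Reagents that add atoms: chloromethyl methyl ether, COCCl
Why: O-alkylation of the phenoxide (MOM protection) masks the chelated phenol so that it cannot act as a competing nucleophile or deactivate the ring in the copper coupling.

Step 7
Reactants: 9 7-bromo-5-(methoxymethoxy)-2,2-dimethyl-2H-chromene-6-carbaldehyde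
Product: 10 7-bromo-5-(methoxymethoxy)-2,2-dimethyl-2H-chromene-6-carboxylic acid
Conditions: NaClO2 (3 equiv), NaH2PO4 (3 equiv), 2-methyl-2-butene (20 equiv), t-BuOH/THF/H2O, 0 °C to rt
Reagents that add atoms: sodium chlorite, [Na+].[O-]Cl=O
Why: Pinnick oxidation converts the hindered aldehyde to the acid under buffered conditions, with 2-methyl-2-butene scavenging hypochlorous acid so the chromene alkene and the MOM ether survive.

**Fragment B**

Step 8
Reactants: 11 hydroquinone (benzene-1,4-diol)
Product: 12 1,4-bis(methoxymethoxy)benzene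
Conditions: NaH (2.5 equiv), DMF, 0 °C; MOMCl (2.5 equiv), 0 °C to rt
Reagents that add atoms: chloromethyl methyl ether, COCCl
Why: Williamson-type acetal formation installs two MOM ethers, which are both protecting groups and strong directing groups for ortho-lithiation.

Step 9
Reactants: 12 1,4-bis(methoxymethoxy)benzene
Product: 15 2,5-bis(methoxymethoxy)phenol, via aryllithium 13 (not isolated), via dimethyl arylboronate 14 (not isolated)
Conditions: n-BuLi (1.1 equiv), THF, 0 °C to rt; B(OMe)3 (1.5 equiv), −78 °C to rt; then 30% H2O2, 2 M NaOH, 0 °C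
Reagents that add atoms: hydrogen peroxide, OO (phenol oxygen of 15); n-butyllithium, [Li]CCCC (lithium of intermediate 13 only); trimethyl borate, COB(OC)OC (boron and methoxy groups of intermediate 14 only)
Why: Directed ortho-metalation (all four ring positions are equivalent) followed by borylation and oxidative C–B to C–O conversion delivers the phenol.

Step 10
Reactants: 15 2,5-bis(methoxymethoxy)phenol
Product: 16 2-methoxy-1,4-bis(methoxymethoxy)benzene
Conditions: MeI (1.5 equiv), K2CO3 (2 equiv), acetone, reflux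
Reagents that add atoms: iodomethane, CI
Why: Williamson methylation installs the methoxy group of the target on the only free phenol.

Step 11
Reactants: 16 2-methoxy-1,4-bis(methoxymethoxy)benzene
Product: 17 1-bromo-4-methoxy-2,5-bis(methoxymethoxy)benzene
Conditions: NBS (1.05 equiv), MeCN, 0 °C, dark
Reagents that add atoms: N-bromosuccinimide, BrN1C(=O)CCC1=O
Why: Electrophilic aromatic bromination takes the unhindered position para to the methoxy group and ortho to a MOM ether, as 1,2,4-trialkoxybenzenes do.

Step 12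
Reactants: 17 1-bromo-4-methoxy-2,5-bis(methoxymethoxy)benzene
Product: 20 4-methoxy-2,5-bis(methoxymethoxy)phenol, via aryllithium 18 (not isolated), via dimethyl arylboronate 19 (not isolated)
Conditions: n-BuLi (1.05 equiv), THF, −78 °C; B(OMe)3 (1.5 equiv), −78 °C to rt; then 30% H2O2, 2 M NaOH, 0 °C; Na2S2O3 quench
Reagents that add atoms: hydrogen peroxide, OO (phenol oxygen of 20); n-butyllithium, [Li]CCCC (lithium of intermediate 18 only); trimethyl borate, COB(OC)OC (boron and methoxy groups of intermediate 19 only)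
Why: Bromine–lithium exchange is faster than deprotonation at −78 °C, so borylation and oxidation place the hydroxyl exactly at the former C–Br position.

Step 13
Reactants: 20 4-methoxy-2,5-bis(methoxymethoxy)phenol
Product: 21 [4-methoxy-2,5-bis(methoxymethoxy)phenoxy]tri(propan-2-yl)silane
Conditions: TIPSCl (1.2 equiv), imidazole (2.5 equiv), DMF, rt
Reagents that add atoms: chlorotri(propan-2-yl)silane, CC(C)[Si](Cl)(C(C)C)C(C)C
Why: Silylation masks the phenol as a bulky, non-coordinating ether that shields its ortho C–H from the next lithiation.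

Step 14
Reactants: 21 [4-methoxy-2,5-bis(methoxymethoxy)phenoxy]tri(propan-2-yl)silane; 22 1-bromo-3-methylbut-2-ene (prenyl bromide)
Product: 24 [4-methoxy-2,5-bis(methoxymethoxy)-3-(3-methylbut-2-en-1-yl)phenoxy]tri(propan-2-yl)silane, via aryllithium 23 (not isolated)
Conditions: n-BuLi (1.2 equiv), THF, 0 °C to rt; then CuBr·SMe2 (10 mol%), prenyl bromide (1.3 equiv), −78 to 0 °C
Reagents that add atoms: n-butyllithium, [Li]CCCC (lithium of intermediate 23 only; no reagent atom remains in 24)
Why: Directed ortho-metalation occurs at the C–H flanked by OMe and OMOM (two cooperating directing groups, whereas the other C–H is shielded by the TIPS ether), and copper-catalysed SN2 allylation then gives the linear prenyl group.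

Step 15
Reactants: 24 [4-methoxy-2,5-bis(methoxymethoxy)-3-(3-methylbut-2-en-1-yl)phenoxy]tri(propan-2-yl)silane
Product: 25 4-methoxy-2,5-bis(methoxymethoxy)-3-(3-methylbut-2-en-1-yl)phenol
Conditions: TBAF (1.1 equiv), THF, 0 °C, argon; aqueous NH4Cl work-up
Reagents that add atoms: none
Why: Fluoride-mediated desilylation frees the single phenol needed for the coupling and leaves the MOM ethers and the prenyl group intact.

**Union and endgame**

Step 16
Reactants: 10 7-bromo-5-(methoxymethoxy)-2,2-dimethyl-2H-chromene-6-carboxylic acid; 25 4-methoxy-2,5-bis(methoxymethoxy)-3-(3-methylbut-2-en-1-yl)phenol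
Product: 26 7-[4-methoxy-2,5-bis(methoxymethoxy)-3-(3-methylbut-2-en-1-yl)phenoxy]-5-(methoxymethoxy)-2,2-dimethyl-2H-chromene-6-carboxylic acid
Conditions: CuI (20 mol%), Cs2CO3 (3 equiv), degassed DMF, 100 °C, argon; work-up at pH 4, 0 °C
Reagents that add atoms: none
Why: Ullmann condensation (copper-catalysed C–O coupling) is accelerated by the ortho-carboxylate of the 2-bromobenzoic acid, and because 25 has one free phenol and 10 one bromide only a single diaryl ether can form.

Step 17
Reactants: 26 (tris-MOM diaryl ether acid)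
Product: 27 7-[2,5-dihydroxy-4-methoxy-3-(3-methylbut-2-en-1-yl)phenoxy]-5-hydroxy-2,2-dimethyl-2H-chromene-6-carboxylic acid
Conditions: TMSOTf (8 equiv), 2,2'-bipyridyl (12 equiv), MeCN, 0 °C to rt, argon; aqueous work-up
Reagents that add atoms: none
Why: Aryl MOM ethers are cleaved by the buffered silyl triflate/bipyridyl system without protic acid, which avoids chroman formation from the prenyl group and its neighbouring phenol and avoids decarboxylation of the electron-rich acid.

Step 18
Reactants: 27 (trihydroxy diaryl ether acid)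
Product: 28 Garcinisidone B
Conditions: DCC (1.5 equiv), THF/CH2Cl2 (2 mM), 0 °C to rt, argon
Reagents that add atoms: none
Why: Carbodiimide-mediated lactonisation (Steglich-type, run without DMAP) closes the seven-membered depsidone ring, because only the phenol ortho to the diaryl ether oxygen can reach the activated carboxyl group.

**Compound list**
1 | resorcinol (benzene-1,3-diol) | Oc1cccc(O)c1 | starting material
2 | 1,3-dimethoxybenzene | COc1cccc(OC)c1 | intermediate
3 | 2-(3,5-dimethoxyphenyl)-4,4,5,5-tetramethyl-1,3,2-dioxaborolane (formed in the flask) | COc1cc(OC)cc(c1)B1OC(C)(C)C(C)(C)O1 | intermediate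
4 | 1-bromo-3,5-dimethoxybenzene | COc1cc(Br)cc(OC)c1 | intermediate
5 | 2-bromo-4,6-dimethoxybenzaldehyde | COc1cc(Br)c(C=O)c(OC)c1 | intermediate
6 | 2-bromo-4,6-dihydroxybenzaldehyde | Oc1cc(Br)c(C=O)c(O)c1 | intermediate
7 | 3-methylbut-2-enal | CC(C)=CC=O | starting material
8 | 7-bromo-5-hydroxy-2,2-dimethyl-2H-chromene-6-carbaldehyde | CC1(C)C=Cc2c(O1)cc(Br)c(C=O)c2O | intermediate
9 | 7-bromo-5-(methoxymethoxy)-2,2-dimethyl-2H-chromene-6-carbaldehyde | CC1(C)C=Cc2c(O1)cc(Br)c(C=O)c2OCOC | intermediate
10 | 7-bromo-5-(methoxymethoxy)-2,2-dimethyl-2H-chromene-6-carboxylic acid | CC1(C)C=Cc2c(O1)cc(Br)c(C(=O)O)c2OCOC | intermediate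
11 | hydroquinone (benzene-1,4-diol) | Oc1ccc(O)cc1 | starting material
12 | 1,4-bis(methoxymethoxy)benzene | COCOc1ccc(OCOC)cc1 | intermediate
13 | [2,5-bis(methoxymethoxy)phenyl]lithium (formed in the flask) | [Li]c1cc(OCOC)ccc1OCOC | intermediate
14 | dimethyl [2,5-bis(methoxymethoxy)phenyl]boronate (formed in the flask) | COCOc1ccc(OCOC)c(c1)B(OC)OC | intermediate
15 | 2,5-bis(methoxymethoxy)phenol | COCOc1ccc(OCOC)c(O)c1 | intermediate
16 | 2-methoxy-1,4-bis(methoxymethoxy)benzene | COCOc1ccc(OCOC)c(OC)c1 | intermediate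
17 | 1-bromo-4-methoxy-2,5-bis(methoxymethoxy)benzene | COCOc1cc(Br)c(OCOC)cc1OC | intermediate
18 | [4-methoxy-2,5-bis(methoxymethoxy)phenyl]lithium (formed in the flask) | COCOc1cc([Li])c(OCOC)cc1OC | intermediate
19 | dimethyl [4-methoxy-2,5-bis(methoxymethoxy)phenyl]boronate (formed in the flask) | COCOc1cc(B(OC)OC)c(OCOC)cc1OC | intermediate
20 | 4-methoxy-2,5-bis(methoxymethoxy)phenol | COCOc1cc(O)c(OCOC)cc1OC | intermediate
21 | [4-methoxy-2,5-bis(methoxymethoxy)phenoxy]tri(propan-2-yl)silane | COCOc1cc(O[Si](C(C)C)(C(C)C)C(C)C)c(OCOC)cc1OC | intermediate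
22 | 1-bromo-3-methylbut-2-ene (prenyl bromide) | CC(C)=CCBr | starting material
23 | {2-methoxy-3,6-bis(methoxymethoxy)-5-[tri(propan-2-yl)silyloxy]phenyl}lithium (formed in the flask) | COCOc1cc(O[Si](C(C)C)(C(C)C)C(C)C)c(OCOC)c([Li])c1OC | intermediate
24 | [4-methoxy-2,5-bis(methoxymethoxy)-3-(3-methylbut-2-en-1-yl)phenoxy]tri(propan-2-yl)silane | COCOc1cc(O[Si](C(C)C)(C(C)C)C(C)C)c(OCOC)c(CC=C(C)C)c1OC | intermediate
25 | 4-methoxy-2,5-bis(methoxymethoxy)-3-(3-methylbut-2-en-1-yl)phenol | COCOc1cc(O)c(OCOC)c(CC=C(C)C)c1OC | intermediate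
26 | 7-[4-methoxy-2,5-bis(methoxymethoxy)-3-(3-methylbut-2-en-1-yl)phenoxy]-5-(methoxymethoxy)-2,2-dimethyl-2H-chromene-6-carboxylic acid | CC1(C)C=Cc2c(O1)cc(Oc1cc(OCOC)c(OC)c(CC=C(C)C)c1OCOC)c(C(=O)O)c2OCOC | intermediate
27 | 7-[2,5-dihydroxy-4-methoxy-3-(3-methylbut-2-en-1-yl)phenoxy]-5-hydroxy-2,2-dimethyl-2H-chromene-6-carboxylic acid | CC1(C)C=Cc2c(O1)cc(Oc1cc(O)c(OC)c(CC=C(C)C)c1O)c(C(=O)O)c2O | intermediate
28 | Garcinisidone B | COc1c(O)cc2c(c1CC=C(C)C)OC(=O)c1c(cc3c(c1O)C=CC(C)(C)O3)O2 | target

**Step count and risks**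

Total step count: 18 (steps 1–7 fragment A, steps 8–15 fragment B, steps 16–18 after the union).
Longest linear sequence: 11 steps (steps 8–15, then 16–18).

Most likely to fail, first: step 14. The lithiation of 21 must choose the C–H between OMe and OMOM over the C–H between OMOM and OTIPS. If it does not, the prenyl group is placed by a sigmatropic route that sets out from 15 and replaces steps 10–15. NBS bromination para to the free hydroxyl gives 4-bromo-2,5-bis(methoxymethoxy)phenol F1. O-Alkylation with 3-chloro-3-methylbut-1-yne (K2CO3, KI, catalytic CuI, acetone) gives 1-bromo-2,5-bis(methoxymethoxy)-4-[(2-methylbut-3-yn-2-yl)oxy]benzene F2. Semi-hydrogenation (H2, Pd/CaCO3 poisoned with Pb(OAc)2, quinoline) gives 1-bromo-2,5-bis(methoxymethoxy)-4-[(2-methylbut-3-en-2-yl)oxy]benzene F3. Heating in toluene at 110 °C brings about the aromatic Claisen rearrangement to the only free ortho position and gives 4-bromo-3,6-bis(methoxymethoxy)-2-(3-methylbut-2-en-1-yl)phenol F4. Methylation (MeI, K2CO3) gives 1-bromo-4-methoxy-2,5-bis(methoxymethoxy)-3-(3-methylbut-2-en-1-yl)benzene F5. Palladium-catalysed hydroxylation of the aryl bromide (Pd2(dba)3, t-BuXPhos, KOH, dioxane/H2O, 100 °C) then comes back to the route at 25.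

Second: step 16. The 2,6-disubstituted, electron-rich bromo acid 10 may couple slowly or lose CO2 under copper and heat. The fallback makes the ether one oxidation level lower and sets out from 9 (with 25). Copper-catalysed coupling activated by the ortho-formyl group (CuI, picolinic acid, K3PO4, DMSO, 90 °C) gives 7-[4-methoxy-2,5-bis(methoxymethoxy)-3-(3-methylbut-2-en-1-yl)phenoxy]-5-(methoxymethoxy)-2,2-dimethyl-2H-chromene-6-carbaldehyde F6. Pinnick oxidation of F6 (NaClO2, NaH2PO4, 2-methyl-2-butene) comes back to the route at 26.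

Third: step 18. The free acid 27 carries an air-sensitive hydroquinone and three phenols, so oxidation or intermolecular acylation can compete with ring closure. The fallback activates the carboxyl group before the phenols are unmasked and sets out from 26. DCC and pentafluorophenol give pentafluorophenyl 7-[4-methoxy-2,5-bis(methoxymethoxy)-3-(3-methylbut-2-en-1-yl)phenoxy]-5-(methoxymethoxy)-2,2-dimethyl-2H-chromene-6-carboxylate F7. MOM removal with TMSOTf/2,2'-bipyridyl gives pentafluorophenyl 7-[2,5-dihydroxy-4-methoxy-3-(3-methylbut-2-en-1-yl)phenoxy]-5-hydroxy-2,2-dimethyl-2H-chromene-6-carboxylate F8, which is not isolated. NaHCO3 at high dilution closes F8 to the lactone, so the route is rejoined at 28 without passing through 27.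

**Further compounds**
F1 | step 14 | 4-bromo-2,5-bis(methoxymethoxy)phenol | Oc1cc(OCOC)c(Br)cc1OCOC
F2 | step 14 | 1-bromo-2,5-bis(methoxymethoxy)-4-[(2-methylbut-3-yn-2-yl)oxy]benzene | C#CC(C)(C)Oc1cc(OCOC)c(Br)cc1OCOC
F3 | step 14 | 1-bromo-2,5-bis(methoxymethoxy)-4-[(2-methylbut-3-en-2-yl)oxy]benzene | C=CC(C)(C)Oc1cc(OCOC)c(Br)cc1OCOC
F4 | step 14 | 4-bromo-3,6-bis(methoxymethoxy)-2-(3-methylbut-2-en-1-yl)phenol | Oc1c(CC=C(C)C)c(OCOC)c(Br)cc1OCOC
F5 | step 14 | 1-bromo-4-methoxy-2,5-bis(methoxymethoxy)-3-(3-methylbut-2-en-1-yl)benzene | COc1c(CC=C(C)C)c(OCOC)c(Br)cc1OCOC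
F6 | step 16 | 7-[4-methoxy-2,5-bis(methoxymethoxy)-3-(3-methylbut-2-en-1-yl)phenoxy]-5-(methoxymethoxy)-2,2-dimethyl-2H-chromene-6-carbaldehyde | CC1(C)C=Cc2c(O1)cc(Oc1cc(OCOC)c(OC)c(CC=C(C)C)c1OCOC)c(C=O)c2OCOC
F7 | step 18 | pentafluorophenyl 7-[4-methoxy-2,5-bis(methoxymethoxy)-3-(3-methylbut-2-en-1-yl)phenoxy]-5-(methoxymethoxy)-2,2-dimethyl-2H-chromene-6-carboxylate | CC1(C)C=Cc2c(O1)cc(Oc1cc(OCOC)c(OC)c(CC=C(C)C)c1OCOC)c(C(=O)Oc1c(F)c(F)c(F)c(F)c1F)c2OCOC
F8 | step 18 | pentafluorophenyl 7-[2,5-dihydroxy-4-methoxy-3-(3-methylbut-2-en-1-yl)phenoxy]-5-hydroxy-2,2-dimethyl-2H-chromene-6-carboxylate | CC1(C)C=Cc2c(O1)cc(Oc1cc(O)c(OC)c(CC=C(C)C)c1O)c(C(=O)Oc1c(F)c(F)c(F)c(F)c1F)c2O
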